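**Strategy.** Ring B is closed by a Diels–Alder reaction, so the route rests on a ring A diene; ring A itself (C1–C5 and C10, drimane numbering) is made by one-carbon ring expansion. In the key step the silyl enol ether of 2,2-dimethylcyclopentanone adds chloro(methyl)carbene and the resulting bicyclo[3.1.0]hexane opens to 2,6,6-trimethylcyclohex-2-enone: C10 and its methyl are inserted between C5 and C1 of ring A, and the quaternary C4 makes the insertion regiospecific. The enone C5(=O)–C10(CH3)=C1 then accepts oxygen at C1 and a vinyl group at C5; cycloaddition with dimethyl acetylenedicarboxylate sets C10, and epoxide hydrogenolysis sets the C5 hydroxyl.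

Key step: step 2

Remark on the chemistry: drimane numbering is used throughout (ring A: C1, C2, C3, C4, C5, C10; ring B: C5 to C10; C11 on C9, C12 on C8; β is the face of the C10 methyl). The target SMILES is read as the (1R,5R,9R,10S) isomer, i.e. 1β-acyloxy, 5α-OH, 9α-H, 10β-CH3.

Step 1
Reactants: 1 2,2-dimethylcyclopentan-1-one
Product: 2 5,5-dimethyl-1-(trimethylsilyloxy)cyclopent-1-ene
Conditions: LiN(iPr)2 (LDA), THF, −78 °C; Me3SiCl, −78 °C → rt
Reagents that add atoms: chlorotrimethylsilane, C[Si](C)(C)Cl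
Why: Enolate formation and O-silylation (silyl enol ether synthesis) can give only one regioisomer, because the carbon that becomes C4 is quaternary and only the future C1 carries α-hydrogens.

Step 2
Reactants: 2 5,5-dimethyl-1-(trimethylsilyloxy)cyclopent-1-ene; 3 1,1-dichloroethane
Product: 5 2,6,6-trimethylcyclohex-2-en-1-one, via chlorocyclopropane 4 (not isolated)
Conditions: n-BuLi, Et2O, −35 °C → 0 °C; then toluene, 110 °C
Reagents that add atoms: none
Why: n-Butyllithium deprotonates 3 and loss of LiCl gives chloro(methyl)carbene, which adds in a [2+1] cycloaddition to the electron-rich enol ether bond of 2 (future C5=C1), so that the carbene carbon becomes C10 with its methyl; on heating, 4 ionizes at C–Cl with disrotatory cyclopropyl-to-allyl electrocyclic opening, assisted by the silyloxy lone pair, and loss of Me3SiCl gives enone 5. The closest known reaction type is the halocarbene one-carbon ring expansion of cyclic silyl enol ethers to 2-substituted cycloalk-2-enones. No ring is closed by cyclization: the cyclopropane arises by cheletropic addition, and ring A arises when the bond shared by the three- and five-membered rings (C5–C1) breaks, so the five-membered ring grows by one atom. No stereocenter is left in 5, and the two C–Cl epimers of 4 should converge. The selectivity needed is regiochemical (insertion between C5 and C1 only) and is secured by the quaternary C4, which allows a single enol ether, and by orbital symmetry, which breaks the bond opposite the departing chloride; the epimer with chloride anti to the five-membered ring should open more slowly and may need longer heating.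

Step 3
Reactants: 5 2,6,6-trimethylcyclohex-2-en-1-one
Product: 7 (3R)-3-hydroxy-2,6,6-trimethylcyclohexan-1-one (C2 epimers), via boronate 6 (not isolated)
Conditions: CuCl (cat.), NaOtBu (cat.), Josiphos-type bisphosphine (enantiomer chosen to give 3R), B2pin2, MeOH, THF, rt; then NaBO3·4H2O, THF/H2O
Reagents that add atoms: bis(pinacolato)diboron, CC1(C)OB(OC1(C)C)B1OC(C)(C)C(C)(C)O1 (boron of 6); sodium perborate, [Na+].[O-]OB=O (oxygen of 7)
Why: Copper-catalysed conjugate borylation (a monovalent copper boryl adds 1,4) places boron on the unsubstituted β-carbon C1 with the chiral bisphosphine selecting the enone face, and perborate oxidation replaces C–B by C–O with retention to set the 1R carbinol; the C10 epimers do not matter because C10 becomes sp2 in step 5.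

Step 4
Reactants: 7 (3R)-3-hydroxy-2,6,6-trimethylcyclohexan-1-one
Product: 8 (3R)-3-(tert-butyldimethylsilyloxy)-2,6,6-trimethylcyclohexan-1-one
Conditions: TBSCl, imidazole, DMF, rt
Reagents that add atoms: tert-butyldimethylsilyl chloride, CC(C)(C)[Si](C)(C)Cl
Why: Silylation of the secondary alcohol protects C1–OH and supplies the bulky group that later steers the cycloaddition.

Step 5
Reactants: 8 (3R)-3-(tert-butyldimethylsilyloxy)-2,6,6-trimethylcyclohexan-1-one
Product: 9 (3R)-3-(tert-butyldimethylsilyloxy)-2,6,6-trimethylcyclohex-1-en-1-yl trifluoromethanesulfonate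
Conditions: KN(SiMe3)2 (KHMDS), THF, −78 °C; PhNTf2, −78 → 0 °C
Reagents that add atoms: N-phenylbis(trifluoromethanesulfonimide), O=S(=O)(N(c1ccccc1)S(=O)(=O)C(F)(F)F)C(F)(F)F
Why: The hindered amide base removes the only α-proton (C10–H, C4 being quaternary) at low temperature, where β-elimination of the silyloxy group should be slow, and O-triflation of the enolate gives the tetrasubstituted enol triflate regiospecifically.

Step 6
Reactants: 9 (3R)-3-(tert-butyldimethylsilyloxy)-2,6,6-trimethylcyclohex-1-en-1-yl trifluoromethanesulfonate; 10 tributyl(vinyl)stannane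
Product: 11 tert-butyldimethyl{[(1R)-2,4,4-trimethyl-3-vinylcyclohex-2-en-1-yl]oxy}silane
Conditions: Pd(PPh3)4 (cat.), LiCl, THF, 65 °C
Reagents that add atoms: none
Why: Stille coupling (zerovalent palladium, LiCl to assist the triflate) joins the vinyl group to C5 and keeps the C5=C10 double bond, giving the ring A diene.

Step 7
Reactants: 11 tert-butyldimethyl{[(1R)-2,4,4-trimethyl-3-vinylcyclohex-2-en-1-yl]oxy}silane; 12 dimethyl but-2-ynedioate
Product: 13 dimethyl 1β-(tert-butyldimethylsilyloxy)drima-5,8-diene-11,12-dioate (10β-CH3)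
Conditions: neat (excess 12), BHT (cat.), 110 °C, sealed tube
Reagents that add atoms: none
Why: The thermal Diels–Alder reaction with the symmetrical alkyne closes ring B by forming C7–C8 and C9–C10 and creates the quaternary C10; the C1 silyloxy group, held pseudoaxial by allylic strain against the C10 methyl, shields its own face, so the dienophile should add anti and the C10 methyl ends cis (β) to the C1 oxygen.

Step 8
Reactants: 13 dimethyl 1β-(tert-butyldimethylsilyloxy)drima-5,8-diene-11,12-dioate
Product: 14 dimethyl 1β-(tert-butyldimethylsilyloxy)drima-5,7-diene-11,12-dioate (9α-H, 9β-CO2Me)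
Conditions: KN(SiMe3)2 (KHMDS), THF, −78 °C; then AcOH, −78 °C
Reagents that add atoms: none
Why: Deprotonation of the doubly allylic C7–H gives the extended enolate of the C9 ester, and kinetic α-protonation at C9 (deconjugative protonation of a dienolate) from the face opposite the axial C10 methyl should set 9α-H and leave the conjugated 5,7-diene.

Step 9
Reactants: 14 dimethyl 1β-(tert-butyldimethylsilyloxy)drima-5,7-diene-11,12-dioate
Product: 15 dimethyl 1β-(tert-butyldimethylsilyloxy)-5α,6α-epoxydrim-7-ene-11,12-dioate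
Conditions: mCPBA, NaHCO3, CH2Cl2, 0 °C
Reagents that add atoms: meta-chloroperbenzoic acid, OOC(=O)c1cccc(Cl)c1
Why: Prilezhaev epoxidation selects the electron-rich C5=C6 bond over the ester-conjugated C7=C8 bond and should come from the α-face, away from the axial β-methyls on C10 and C4, to set the 5α-oxygen.

Step 10
Reactants: 15 dimethyl 1β-(tert-butyldimethylsilyloxy)-5α,6α-epoxydrim-7-ene-11,12-dioate
Product: 16 dimethyl 1β-(tert-butyldimethylsilyloxy)-5α-hydroxydrim-7-ene-11,12-dioate
Conditions: Pd2(dba)3·CHCl3 (cat.), n-Bu3P, HCO2H, Et3N, 1,4-dioxane, rt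
Reagents that add atoms: none
Why: Zerovalent palladium opens the alkenyl epoxide at the allylic C6–O bond to a π-allyl complex and formate-derived hydride is delivered to C6 (palladium-catalysed hydrogenolysis of a γ,δ-epoxy enoate to the δ-hydroxy enoate), so C5 keeps its α-oxygen and C7=C8 stays conjugated.

Step 11
Reactants: 16 dimethyl 1β-(tert-butyldimethylsilyloxy)-5α-hydroxydrim-7-ene-11,12-dioate
Product: 17 1β-(tert-butyldimethylsilyloxy)drim-7-ene-5α,11,12-triol
Conditions: iBu2AlH (DIBAL-H, excess), CH2Cl2, −78 → 0 °C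
Reagents that add atoms: none
Why: Aluminium hydride reduction of both esters (1,2-reduction of the enoate) gives the 11,12-diol and removes the only epimerizable α-carbonyl position at C9 without changing it.

Step 12
Reactants: 17 1β-(tert-butyldimethylsilyloxy)drim-7-ene-5α,11,12-triol
Product: 18 drim-7-ene-1β,5α,11,12-tetraol
Conditions: Bu4NF (TBAF), THF, 50 °C
Reagents that add atoms: none
Why: Fluoride-driven desilylation frees C1–OH, and no base-sensitive center remains at this stage.

Step 13
Reactants: 18 drim-7-ene-1β,5α,11,12-tetraol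
Product: 19 11,12-bis(triethylsilyloxy)drim-7-ene-1β,5α-diol
Conditions: Et3SiCl (2.1 equiv), imidazole, CH2Cl2/DMF, −20 → 0 °C
Reagents that add atoms: chlorotriethylsilane, CC[Si](CC)(CC)Cl
Why: Silylation is governed by steric access, so the two primary hydroxyls should react while the neopentyl-type secondary C1–OH and the tertiary C5–OH stay free.

Step 14
Reactants: 20 (E)-4-hydroxycinnamic acid
Product: 22 (E)-4-(tert-butyldimethylsilyloxy)cinnamic acid, via bis-silyl derivative 21 (not isolated)
Conditions: TBSCl (2.2 equiv), imidazole, DMF, rt; then AcOH, THF/H2O, rt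
Reagents that add atoms: tert-butyldimethylsilyl chloride, CC(C)(C)[Si](C)(C)Cl
Why: Both acidic OH groups are silylated and the much more labile silyl ester is then hydrolysed selectively, leaving the phenol protected.

Step 15
Reactants: 19 11,12-bis(triethylsilyloxy)drim-7-ene-1β,5α-diol; 22 (E)-4-(tert-butyldimethylsilyloxy)cinnamic acid
Product: 24 1β-[(E)-4-(tert-butyldimethylsilyloxy)cinnamoyloxy]-11,12-bis(triethylsilyloxy)drim-7-en-5α-ol, via mixed anhydride 23 (not isolated)
Conditions: 2,4,6-trichlorobenzoyl chloride, Et3N, THF, rt; then 19, DMAP, toluene, 50 °C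
Reagents that add atoms: 2,4,6-trichlorobenzoyl chloride, O=C(Cl)c1c(Cl)cc(Cl)cc1Cl (its acyl group is in 23 only)
Why: Yamaguchi esterification through the mixed anhydride and DMAP acylates the hindered secondary C1–OH with retention at C1, the tertiary C5–OH being unreactive.

Step 16
Reactants: 24 1β-[(E)-4-(tert-butyldimethylsilyloxy)cinnamoyloxy]-11,12-bis(triethylsilyloxy)drim-7-en-5α-ol
Product: 25 1β-[(E)-4-(tert-butyldimethylsilyloxy)cinnamoyloxy]drim-7-ene-5α,11,12-triol
Conditions: PPTS (cat.), MeOH/CH2Cl2, 0 °C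
Reagents that add atoms: none
Why: Mild acidic methanolysis cleaves the primary triethylsilyl ethers while the aryl tert-butyldimethylsilyl ether and the cinnamate should survive.

Step 17
Reactants: 25 1β-[(E)-4-(tert-butyldimethylsilyloxy)cinnamoyloxy]drim-7-ene-5α,11,12-triol
Product: 26 1β-[(E)-4-(tert-butyldimethylsilyloxy)cinnamoyloxy]-5α-hydroxydrim-7-ene-11,12-dial
Conditions: (COCl)2, DMSO, CH2Cl2, −78 °C; Et3N, −78 → −30 °C
Reagents that add atoms: none
Why: Swern oxidation converts both primary alcohols to aldehydes; both alkoxysulfonium ions form before the base is added, which avoids lactol formation, and the short cold exposure to amine should leave C9 untouched.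

Step 18
Reactants: 26 1β-[(E)-4-(tert-butyldimethylsilyloxy)cinnamoyloxy]-5α-hydroxydrim-7-ene-11,12-dial
Product: 27 1β-[(E)-4-hydroxycinnamoyloxy]-5α-hydroxydrim-7-ene-11,12-dial (target)
Conditions: HF·pyridine, pyridine, THF, 0 °C
Reagents that add atoms: none
Why: Acidic fluoride cleaves the aryl silyl ether without strong base, so the dialdehyde and the C9 configuration should be preserved.

**Compound list**

1 | 2,2-dimethylcyclopentan-1-one | CC1(C)CCCC1=O | starting material
2 | 5,5-dimethyl-1-(trimethylsilyloxy)cyclopent-1-ene | C[Si](C)(C)OC1=CCCC1(C)C | intermediate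
3 | 1,1-dichloroethane | CC(Cl)Cl | starting material
4 | 6-chloro-2,2,6-trimethyl-1-(trimethylsilyloxy)bicyclo[3.1.0]hexane (both C6 epimers) | C[Si](C)(C)OC12C(C)(Cl)C1CCC2(C)C | intermediate (not isolated)
5 | 2,6,6-trimethylcyclohex-2-en-1-one | CC1=CCCC(C)(C)C1=O | intermediate
6 | (3R)-2,6,6-trimethyl-3-(4,4,5,5-tetramethyl-1,3,2-dioxaborolan-2-yl)cyclohexan-1-one (C2 epimers) | CC1(C)CC[C@@H](B2OC(C)(C)C(C)(C)O2)C(C)C1=O | intermediate (not isolated)
7 | (3R)-3-hydroxy-2,6,6-trimethylcyclohexan-1-one (C2 epimers) | CC1(C)CC[C@@H](O)C(C)C1=O | intermediate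
8 | (3R)-3-(tert-butyldimethylsilyloxy)-2,6,6-trimethylcyclohexan-1-one (C2 epimers) | CC1(C)CC[C@@H](O[Si](C)(C)C(C)(C)C)C(C)C1=O | intermediate
9 | (3R)-3-(tert-butyldimethylsilyloxy)-2,6,6-trimethylcyclohex-1-en-1-yl trifluoromethanesulfonate | CC1(C)CC[C@@H](O[Si](C)(C)C(C)(C)C)C(C)=C1OS(=O)(=O)C(F)(F)F | intermediate
10 | tributyl(vinyl)stannane | C=C[Sn](CCCC)(CCCC)CCCC | starting material
11 | tert-butyldimethyl{[(1R)-2,4,4-trimethyl-3-vinylcyclohex-2-en-1-yl]oxy}silane | CC1(C)CC[C@@H](O[Si](C)(C)C(C)(C)C)C(C)=C1C=C | intermediate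
12 | dimethyl but-2-ynedioate | COC(=O)C#CC(=O)OC | starting material
13 | dimethyl 1β-(tert-butyldimethylsilyloxy)drima-5,8-diene-11,12-dioate (10β-CH3) | CC1(C)CC[C@@H](O[Si](C)(C)C(C)(C)C)[C@]2(C)C(C(=O)OC)=C(C(=O)OC)CC=C12 | intermediate
14 | dimethyl 1β-(tert-butyldimethylsilyloxy)drima-5,7-diene-11,12-dioate (9α-H) | CC1(C)CC[C@@H](O[Si](C)(C)C(C)(C)C)[C@]2(C)[C@@H](C(=O)OC)C(C(=O)OC)=CC=C12 | intermediate
15 | dimethyl 1β-(tert-butyldimethylsilyloxy)-5α,6α-epoxydrim-7-ene-11,12-dioate (9α-H) | CC1(C)CC[C@@H](O[Si](C)(C)C(C)(C)C)[C@]2(C)[C@@H](C(=O)OC)C(C(=O)OC)=C[C@H]3[C@@]12O3 | intermediate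
16 | dimethyl 1β-(tert-butyldimethylsilyloxy)-5α-hydroxydrim-7-ene-11,12-dioate (9α-H) | CC1(C)CC[C@@H](O[Si](C)(C)C(C)(C)C)[C@]2(C)[C@@H](C(=O)OC)C(C(=O)OC)=CC[C@@]12O | intermediate
17 | 1β-(tert-butyldimethylsilyloxy)drim-7-ene-5α,11,12-triol (9α-H) | CC1(C)CC[C@@H](O[Si](C)(C)C(C)(C)C)[C@]2(C)[C@@H](CO)C(CO)=CC[C@@]12O | intermediate
18 | drim-7-ene-1β,5α,11,12-tetraol (9α-H) | CC1(C)CC[C@@H](O)[C@]2(C)[C@@H](CO)C(CO)=CC[C@@]12O | intermediate
19 | 11,12-bis(triethylsilyloxy)drim-7-ene-1β,5α-diol (9α-H) | CC1(C)CC[C@@H](O)[C@]2(C)[C@@H](CO[Si](CC)(CC)CC)C(CO[Si](CC)(CC)CC)=CC[C@@]12O | intermediate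
20 | (E)-4-hydroxycinnamic acid | OC(=O)/C=C/c1ccc(O)cc1 | starting material
21 | tert-butyldimethylsilyl (E)-4-(tert-butyldimethylsilyloxy)cinnamate | CC(C)(C)[Si](C)(C)OC(=O)/C=C/c1ccc(O[Si](C)(C)C(C)(C)C)cc1 | intermediate (not isolated)
22 | (E)-4-(tert-butyldimethylsilyloxy)cinnamic acid | OC(=O)/C=C/c1ccc(O[Si](C)(C)C(C)(C)C)cc1 | intermediate
23 | (E)-4-(tert-butyldimethylsilyloxy)cinnamic 2,4,6-trichlorobenzoic anhydride | O=C(OC(=O)c1c(Cl)cc(Cl)cc1Cl)/C=C/c1ccc(O[Si](C)(C)C(C)(C)C)cc1 | intermediate (not isolated)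
24 | 1β-[(E)-4-(tert-butyldimethylsilyloxy)cinnamoyloxy]-11,12-bis(triethylsilyloxy)drim-7-en-5α-ol (9α-H) | CC1(C)CC[C@@H](OC(=O)/C=C/c3ccc(O[Si](C)(C)C(C)(C)C)cc3)[C@]2(C)[C@@H](CO[Si](CC)(CC)CC)C(CO[Si](CC)(CC)CC)=CC[C@@]12O | intermediate
25 | 1β-[(E)-4-(tert-butyldimethylsilyloxy)cinnamoyloxy]drim-7-ene-5α,11,12-triol (9α-H) | CC1(C)CC[C@@H](OC(=O)/C=C/c3ccc(O[Si](C)(C)C(C)(C)C)cc3)[C@]2(C)[C@@H](CO)C(CO)=CC[C@@]12O | intermediate
26 | 1β-[(E)-4-(tert-butyldimethylsilyloxy)cinnamoyloxy]-5α-hydroxydrim-7-ene-11,12-dial (9α-H) | CC1(C)CC[C@@H](OC(=O)/C=C/c3ccc(O[Si](C)(C)C(C)(C)C)cc3)[C@]2(C)[C@@H](C=O)C(C=O)=CC[C@@]12O | intermediate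
27 | (1R,5R,9R,10S)-1β-[(E)-4-hydroxycinnamoyloxy]-5α-hydroxydrim-7-ene-11,12-dial | CC1(C)CC[C@@H](OC(=O)/C=C/c2ccc(O)cc2)[C@]2(C)[C@@H](C=O)C(C=O)=CC[C@@]12O | target

**Step count.** Total: 18 steps. Longest linear sequence: 17 steps (steps 1–13 and 15–18); step 14 is a one-step side branch.

**Steps most likely to fail**

1. Step 3. What may go wrong: slow or poorly face-selective conjugate borylation of the α-methyl enone beside a quaternary carbon, giving low enantiomeric purity at C1. The β-silyloxy ketone derived from it may also lose its silyloxy group by β-elimination on enolization in step 5. The fallback sets out from 5 and comes back to the route at 11. CH2=CHMgBr with CeCl3 adds 1,2 to 5 to give 2,6,6-trimethyl-1-vinylcyclohex-2-en-1-ol F1. Oxidative 1,3-transposition with pyridinium chlorochromate, [C5H5NH][CrO3Cl], gives 2,4,4-trimethyl-3-vinylcyclohex-2-en-1-one F2. Corey–Bakshi–Shibata reduction ((S)-Me-CBS, BH3·SMe2) sets C1 and gives (1R)-2,4,4-trimethyl-3-vinylcyclohex-2-en-1-ol F3. Silylation with TBSCl and imidazole then gives 11. C1 is set by ketone reduction instead of conjugate addition, and no β-silyloxy enolate is needed.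

2. Step 8. What may go wrong: protonation of the extended enolate at C7 or C5 instead of C9, or from the β-face, which would scramble the double-bond positions or the C9 configuration. The fallback sets out from 13 and comes back at 16. Epoxidation of the electron-rich C5=C6 bond of 13 with mCPBA gives dimethyl 1β-(tert-butyldimethylsilyloxy)-5α,6α-epoxydrim-8-ene-11,12-dioate F4. DBU removes a C7 proton and opens the epoxide (vinylogous E1cB) to dimethyl 1β-(tert-butyldimethylsilyloxy)-5α-hydroxydrima-6,8-diene-11,12-dioate F5. Diimide (TsNHNH2, NaOAc) reduces the disubstituted C6=C7 bond to dimethyl 1β-(tert-butyldimethylsilyloxy)-5α-hydroxydrim-8-ene-11,12-dioate F6. NaOMe in MeOH then equilibrates the double bond to C7=C8 with the equatorial 9β-ester, giving 16. C9 is set under thermodynamic instead of kinetic control.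

3. Step 10. What may go wrong: β-hydride elimination from the π-allyl palladium intermediate, or hydride delivery to C8 instead of C6. The fallback sets out from 15 and comes back at 16. Electron-transfer reduction with SmI2 (THF/MeOH, −78 °C) opens the γ,δ-epoxy enoate to dimethyl 1β-(tert-butyldimethylsilyloxy)-5α-hydroxydrim-6-ene-11,12-dioate F7 (9α-H, C8 epimers). Brief treatment with DBU moves the double bond back into conjugation (C7=C8), giving 16.

**Further compounds**

F1 | step 3 | 2,6,6-trimethyl-1-vinylcyclohex-2-en-1-ol (racemic) | CC1=CCCC(C)(C)C1(O)C=C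
F2 | step 3 | 2,4,4-trimethyl-3-vinylcyclohex-2-en-1-one | CC1(C)CCC(=O)C(C)=C1C=C
F3 | step 3 | (1R)-2,4,4-trimethyl-3-vinylcyclohex-2-en-1-ol | CC1(C)CC[C@@H](O)C(C)=C1C=C
F4 | step 8 | dimethyl 1β-(tert-butyldimethylsilyloxy)-5α,6α-epoxydrim-8-ene-11,12-dioate | CC1(C)CC[C@@H](O[Si](C)(C)C(C)(C)C)[C@]2(C)C(C(=O)OC)=C(C(=O)OC)C[C@H]3[C@@]12O3
F5 | step 8 | dimethyl 1β-(tert-butyldimethylsilyloxy)-5α-hydroxydrima-6,8-diene-11,12-dioate | CC1(C)CC[C@@H](O[Si](C)(C)C(C)(C)C)[C@]2(C)C(C(=O)OC)=C(C(=O)OC)C=C[C@@]12O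
F6 | step 8 | dimethyl 1β-(tert-butyldimethylsilyloxy)-5α-hydroxydrim-8-ene-11,12-dioate | CC1(C)CC[C@@H](O[Si](C)(C)C(C)(C)C)[C@]2(C)C(C(=O)OC)=C(C(=O)OC)CC[C@@]12O
F7 | step 10 | dimethyl 1β-(tert-butyldimethylsilyloxy)-5α-hydroxydrim-6-ene-11,12-dioate (9α-H, C8 epimers) | CC1(C)CC[C@@H](O[Si](C)(C)C(C)(C)C)[C@]2(C)[C@@H](C(=O)OC)C(C(=O)OC)C=C[C@@]12O
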